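The vessel is closed and stirred, and elm is the very flask asked about, charged with twice as much substrate as partner.

| setting | elm | cedar | flask |
|---|---|---|---|
| substrate | 0.083 M | 0.056 M | 0.083 M |
| partner | 0.0415 M | 0.0415 M | 0.0415 M |
| remark | the very flask that is asked about, followed so far | run made earlier |  |
| time |  |  | 12 h |

elm run (percent of the substrate charged): time / h: product / % = 0.833: 19; 1.33: 25; 2.50: 28; 5.00: 32; 10.0: 32

cedar run (percent of the substrate charged): time / min: product / % = 5.00: 1; 15.0: 13; 30.0: 22; 40.0: 22; 60.0: 32

(each reading ± 2 percentage points)

- summer: change nothing and wait 25 h more
- dawn: at 12 h add partner, 100% of the amount charged, then wait 25 h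
- spring: at 12 h add substrate, 50.0% of the amount charged, then wait 25 h
- autumn: at 12 h take out 90% of the released group then present, then wait 25 h

1. product, in percent of the substrate first charged, at 12 h
2. the option that brings most further product ("none" if no option brings more than 2 percentage points) (summer / dawn / spring / autumn / none)
3. product present, in percent of the substrate first charged, after summer
4. product present, in percent of the substrate first charged, after autumn

- additions bring no volume worth counting

Down the elm column, product reads 32% at 5.00 h and again 32% at 10.0 h, so these two elm readings show no rise, though with a scatter of 2 percentage points on each they can hide a slow one. But partner, the limiting reagent, allows 50.0% at one to one, so I carry the partner yield Y, the moles of product per mole of partner charged, which elm reads as 0.640. Cedar shows 0.432 at its last reading, but its readings are still rising, so it offers no level to set beside elm's.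

So I commit to about 32% in elm at 12 h, and I expect from summer a gain within the scatter of 2 points. Dawn adds a full partner charge, which Y values at 32 points more, or 64.0% in all, so dawn is my choice.

The forecast gives 32% (30% to 34%) at 12 h, 32% (30% to 35%) after summer and 40% (33% to 44%) after autumn. It also picks dawn, but it says “Doubling the partner gives about 48%”, which is lower than my figure.

Elm gives 34.6% at 12 h, 38.4% after summer and 38.7% after autumn, and dawn brings 29 points, against the 32 points from Y.

    substrate + partner ⇌ product + released group (K = 1.10, k = 17.0 /M/h)
    partner + released group ⇌ idle adduct, settled at all times (K = 810 /M)
    released group → by-product carried off (k = 0.480 /h)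
    partner → decomposed reagent (k = 0.170 /h)

In elm at 12.0 h the exchange relaxes with a half-life of 0.482 h, short against the 12 h, and 4.2% of the partner charge stands unbound. On the neighbour with 0.17 M of partner, Y asks for 131% of the substrate charged, more than was charged, and that flask gives 81.0%, a partner yield of 0.395.

(The readings are calculated for substances that don't exist; noise was put on by code.)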